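Divide the rate constant of quenching by that of the uncatalysed loss and you have the quench ratio, 60.3 L mol⁻¹, a selectivity factor between two paths of the starting material. Both paths run on the same free starting material at the same moment, so the quenching rate integrates in closed form: the fraction of protic impurity left is exp(−ratio × concentration of uncatalysed product made), with the feed and the enzyme dropping out.

    starting material → uncatalysed product (k1 = 0.73 h⁻¹)
    starting material + protic impurity → quenched substrate (k2 = 44 L mol⁻¹ h⁻¹)
    starting material + target ⇌ idle adduct, settled at all times (K3 = 8.5 L mol⁻¹)
    starting material + enzyme → target + enzyme, rate k4*[starting material]^2.5*[enzyme]/(1 + ([starting material]/Kh4)^2.5) (Kh4 = 0.14 M, k4 = 5.5 × 10⁶ L²·⁵ mol⁻²·⁵ h⁻¹)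

| setting | amber | teal | ochre |
|---|---|---|---|
| starting material | 0.20 M (fed, over 1.0 h) | 0.20 M (fed, over 1.0 h) | 0.20 M (fed, over 1.0 h) |
| protic impurity | 0.0200 M | 0.0400 M | 0.0800 M |
| enzyme | 4.0 µM | 4.0 µM | 4.0 µM |
| time | 2.5 h | 2.5 h | 2.5 h |

1. [target] (only what is free in solution) at the end for amber, teal, ochre, in this order
2. the shape of the row from first to last (falls all the way / rises all the way / falls, then rises / rises, then falls / hardly changes)

- percent here means starting material units held: one idle adduct counts as two
- what is said of target includes idle adduct
- in an amount of target, one idle adduct counts as one target
- the concentration of target that is asked is that of its free form alone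
- "hardly changes" means that all values lie within two and a half points (for a concentration: within two and a half percent of the largest)
- run time (amber): 2.5 h

My reckoning is a chain. First link: let the quench take the entire impurity charge, which leaves 90.0 % of the starting material in amber, 80.0 % in teal and 60.0 % in ochre.

Second link: the enzyme and the uncatalysed loss divide that remainder. Their rates depend on the level of starting material. For a working level I take the charge less half the impurity charge, and of that I guess 28.6 %, the feed time over the feed time plus the run time: 0.0543 M, 0.0514 M, 0.0457 M. At these levels the enzyme's rate law gives it a share of 25.8 %, 24.5 % and 21.7 %. Target, bound form included, is then 23.3 %, 19.6 % and 13.0 % of the charge.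

Third link: the idle adduct. Suppose half the remainder stands when the feed ends and then decays at the uncatalysed rate; the end levels are 0.0301 M, 0.0268 M and 0.0201 M. Dividing target by one plus the balance constant times that level, I commit to 37.0 mM, 32.0 mM and 22.3 mM of free target. My row drops by 5.08 mM from amber to teal and by 9.69 mM from teal to ochre, so its shape is: falls all the way.

The link I can test is the first. Test it on ochre, which holds more impurity than the other flasks. My chain leaves 0.0739 M of uncatalysed product there, and the ratio turns this into 1.17 % of the impurity left. The quench's take shrinks by 0.467 % of the charge, less than the target I reckoned for ochre.

The forecast, a separate judgement and not my reckoning, says 0.04 M, 0.032 M and 0.021 M, falls all the way, holding that “this costs target more than in proportion”.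

The flask gives 0.0363 M, 0.0306 M and 0.0203 M, falls all the way.

At the end of ochre the quenched substrate stands at 39.6 % of the charge. The uncatalysed product of ochre, 37.8 %, put through the quench ratio gives 1.05 % of the impurity left, and the flask holds 1.1 %. In teal the uncatalysed product, 46.6 %, gives 0.365 % by the same ratio, and the flask holds 0.37 %.

(The numbers of this flask were drawn at random within sensible limits, and the outcome is calculated.)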